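**Retrosynthetic overview**
1. Confluentic acid ⇐ (H2/Pd-C, then back one step: ketal hydrolysis) protected depside 24; the depside C(=O)–O bond is cut into ring-A acid 22 and ring-B phenol 11.
2. Ring A: the benzylic C–C(=O) bond of the 2-oxoheptyl chain is made by an intermolecular Claisen-type condensation of the lateral ester dienolate of orsellinate 14 with hexanoyl Weinreb amide 17; the ketone is then masked as a dioxolane.
3. Ring B: built de novo by intermolecular Michael addition of dimethyl malonate to (E)-non-3-en-2-one, Dieckmann closure and aromatisation.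
4. Ring order: ring B is the only ring constructed (steps 1–2); ring A is bought as methyl orsellinate; the two are joined in step 14.

Assumption: the target has no stereocentre and no stereogenic double bond, so it is a single achiral compound and needs no enantiocontrol; the stereocentres of 3, 4 and 5 are racemic and are erased in step 2.

**Route**

Step 1
Reactants: 1 dimethyl malonate; 2 (E)-non-3-en-2-one
Product: 4 methyl 2,4-dioxo-6-pentylcyclohexane-1-carboxylate (racemic keto–enol mixture), via Michael adduct 3 (not isolated)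
Conditions: NaOMe (1.1 equiv), MeOH, reflux, 4 h; then cold aq. HCl
Reagents that add atoms: none
Why: The malonate anion adds to the enone β-carbon (intermolecular Michael addition) and the methyl-ketone enolate of 3 closes the six-membered ring on one ester (Dieckmann, an intramolecular Claisen condensation), driven by the stabilised β-diketone enolate; the two new stereocentres are racemic and disappear in step 2.

Step 2
Reactants: 4 methyl 2,4-dioxo-6-pentylcyclohexane-1-carboxylate
Product: 6 methyl 2,4-dihydroxy-6-pentylbenzoate, via bromodione 5 (not isolated)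
Conditions: Br2 (1.0 equiv), DMF, 0 °C, then 80 °C
Reagents that add atoms: none
Why: Oxidative aromatisation: the enolised 1,3-dione is monobrominated, and HBr-mediated bromine migration, dehydrobromination and tautomerisation give the resorcinol, removing both racemic stereocentres.

Step 3
Reactants: 6 methyl 2,4-dihydroxy-6-pentylbenzoate
Product: 7 methyl 2-hydroxy-4-(methoxymethoxy)-6-pentylbenzoate
Conditions: MOMCl (1.1 equiv), i-Pr2NEt, CH2Cl2, 0 °C to rt
Reagents that add atoms: chloromethyl methyl ether (MOMCl), COCCl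
Why: Regioselective O-alkylation: the 2-OH is deactivated by its hydrogen bond to the ester carbonyl, so only the 4-OH is protected.

Step 4
Reactants: 7 methyl 2-hydroxy-4-(methoxymethoxy)-6-pentylbenzoate
Product: 8 methyl 2-methoxy-4-(methoxymethoxy)-6-pentylbenzoate
Conditions: MeI (3 equiv), K2CO3, DMF, 50 °C
Reagents that add atoms: iodomethane (MeI), CI
Why: Williamson ether synthesis on the only remaining phenol, forced by a polar aprotic solvent and excess MeI.

Step 5
Reactants: 8 methyl 2-methoxy-4-(methoxymethoxy)-6-pentylbenzoate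
Product: 9 2-methoxy-4-(methoxymethoxy)-6-pentylbenzoic acid
Conditions: KOH, DMSO/H2O (4:1), 90 °C; then cold dilute HCl to pH 4
Reagents that add atoms: potassium hydroxide, [K+].[OH-]
Why: Saponification of the di-ortho-substituted ester with poorly solvated hydroxide in DMSO; the MOM ether is base-stable and survives the brief cold acidification.

Step 6
Reactants: 9 2-methoxy-4-(methoxymethoxy)-6-pentylbenzoic acid
Product: 10 benzyl 2-methoxy-4-(methoxymethoxy)-6-pentylbenzoate
Conditions: BnBr, K2CO3, DMF, rt
Reagents that add atoms: benzyl bromide, BrCc1ccccc1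
Why: Carboxylate O-alkylation (SN2) installs the hydrogenolysable benzyl ester without having to attack the hindered carbonyl.

Step 7
Reactants: 10 benzyl 2-methoxy-4-(methoxymethoxy)-6-pentylbenzoate
Product: 11 benzyl 4-hydroxy-2-methoxy-6-pentylbenzoate
Conditions: conc. HCl (cat.), MeOH, 40 °C
Reagents that add atoms: none
Why: Acid-catalysed acetal cleavage removes the MOM group, while the hindered benzyl ester does not transesterify under these mild conditions.

Step 8
Reactants: 12 methyl 2,4-dihydroxy-6-methylbenzoate (methyl orsellinate)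
Product: 13 methyl 2-hydroxy-4-methoxy-6-methylbenzoate
Conditions: MeI (1.05 equiv), K2CO3, acetone, reflux
Reagents that add atoms: iodomethane (MeI), CI
Why: Regioselective Williamson methylation of the non-chelated 4-OH, the 2-OH being tied up by hydrogen bonding to the ester.

Step 9
Reactants: 13 methyl 2-hydroxy-4-methoxy-6-methylbenzoate
Product: 14 methyl 2-(benzyloxy)-4-methoxy-6-methylbenzoate
Conditions: BnBr, K2CO3, DMF, 60 °C
Reagents that add atoms: benzyl bromide, BrCc1ccccc1
Why: Williamson benzylation protects the chelated phenol as an ether that tolerates LiN(i-Pr)2 and KOH and falls off in the final hydrogenolysis.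

Step 10
Reactants: 15 hexanoyl chloride; 16 N,O-dimethylhydroxylamine hydrochloride
Product: 17 N-methoxy-N-methylhexanamide
Conditions: Et3N (2.2 equiv), CH2Cl2, 0 °C to rt
Reagents that add atoms: none
Why: Nucleophilic acyl substitution (Weinreb amide formation) gives a mono-acylating hexanoyl donor.

Step 11
Reactants: 14 methyl 2-(benzyloxy)-4-methoxy-6-methylbenzoate; 17 N-methoxy-N-methylhexanamide
Product: 20 methyl 2-(benzyloxy)-4-methoxy-6-(2-oxoheptyl)benzoate, via benzylic lithium species 18 (not isolated), via tetrahedral lithium alkoxide 19 (not isolated)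
Conditions: LiN(i-Pr)2 (LDA, 2.0 equiv), THF, −78 °C, 30 min; then 17, −78 to −40 °C; aq. NH4Cl
Reagents that add atoms: none
Why: Lateral deprotonation gives the ester-conjugated benzylic anion 18, which is acylated by the Weinreb amide in an intermolecular Claisen-type condensation; the chelated adduct 19 persists until quench, so no over-addition occurs.

Step 12
Reactants: 20 methyl 2-(benzyloxy)-4-methoxy-6-(2-oxoheptyl)benzoate
Product: 21 methyl 2-(benzyloxy)-4-methoxy-6-[(2-pentyl-1,3-dioxolan-2-yl)methyl]benzoate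
Conditions: TMSOCH2CH2OTMS (2 equiv), TMSOTf (5 mol%), CH2Cl2, −78 to −20 °C; pyridine quench
Reagents that add atoms: 1,2-bis(trimethylsilyloxy)ethane, C[Si](C)(C)OCCO[Si](C)(C)C
Why: Noyori ketalisation masks the ketone under aprotic low-temperature conditions, avoiding the acid-promoted enol-lactonisation to an isocoumarin that would otherwise plague every later carboxyl activation.

Step 13
Reactants: 21 methyl 2-(benzyloxy)-4-methoxy-6-[(2-pentyl-1,3-dioxolan-2-yl)methyl]benzoate
Product: 22 2-(benzyloxy)-4-methoxy-6-[(2-pentyl-1,3-dioxolan-2-yl)methyl]benzoic acid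
Conditions: KOH, DMSO/H2O (4:1), 90 °C; then cold dilute HCl to pH 4–5, rapid extraction, used at once
Reagents that add atoms: potassium hydroxide, [K+].[OH-]
Why: Saponification of the hindered ester in aqueous DMSO; the ketal and the benzyl ether are inert to base.

Step 14
Reactants: 22 2-(benzyloxy)-4-methoxy-6-[(2-pentyl-1,3-dioxolan-2-yl)methyl]benzoic acid; 11 benzyl 4-hydroxy-2-methoxy-6-pentylbenzoate
Product: 24 benzyl 4-({2-(benzyloxy)-4-methoxy-6-[(2-pentyl-1,3-dioxolan-2-yl)methyl]benzoyl}oxy)-2-methoxy-6-pentylbenzoate, via O-acylisourea 23 (not isolated)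
Conditions: DCC (1.2 equiv), DMAP (0.2 equiv), CH2Cl2, 0 °C to rt
Reagents that add atoms: none
Why: Steglich esterification under neutral conditions joins the two fragments at the only free phenol and leaves the acid-labile ketal untouched.

Step 15
Reactants: 24 protected depside
Product: 25 benzyl 4-{[2-(benzyloxy)-4-methoxy-6-(2-oxoheptyl)benzoyl]oxy}-2-methoxy-6-pentylbenzoate
Conditions: 1 M aq. HCl/THF (1:3), rt, stopped at full conversion
Reagents that add atoms: water, O
Why: Acid-catalysed ketal hydrolysis releases the dialkyl ketone under conditions too mild to cleave the aryl or benzyl esters.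

Step 16
Reactants: 25 benzyl 4-{[2-(benzyloxy)-4-methoxy-6-(2-oxoheptyl)benzoyl]oxy}-2-methoxy-6-pentylbenzoate
Product: 26 confluentic acid
Conditions: H2 (1 atm), 10% Pd/C, EtOAc, rt
Reagents that add atoms: none
Why: Catalytic hydrogenolysis removes the benzyl ether and the benzyl ester together, and the non-conjugated ketone and the depside ester are not reduced.

**Compound list**
1 | dimethyl malonate | COC(=O)CC(=O)OC | starting material
2 | (E)-non-3-en-2-one | CCCCC/C=C/C(C)=O | starting material
3 | dimethyl 2-(2-oxononan-4-yl)propanedioate (racemic) | CCCCCC(CC(C)=O)C(C(=O)OC)C(=O)OC | intermediate (not isolated)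
4 | methyl 2,4-dioxo-6-pentylcyclohexane-1-carboxylate (racemic, enolised) | CCCCCC1CC(=O)CC(=O)C1C(=O)OC | intermediate
5 | methyl 3-bromo-2,4-dioxo-6-pentylcyclohexane-1-carboxylate | CCCCCC1CC(=O)C(Br)C(=O)C1C(=O)OC | intermediate (not isolated)
6 | methyl 2,4-dihydroxy-6-pentylbenzoate | CCCCCc1cc(O)cc(O)c1C(=O)OC | intermediate
7 | methyl 2-hydroxy-4-(methoxymethoxy)-6-pentylbenzoate | CCCCCc1cc(OCOC)cc(O)c1C(=O)OC | intermediate
8 | methyl 2-methoxy-4-(methoxymethoxy)-6-pentylbenzoate | CCCCCc1cc(OCOC)cc(OC)c1C(=O)OC | intermediate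
9 | 2-methoxy-4-(methoxymethoxy)-6-pentylbenzoic acid | CCCCCc1cc(OCOC)cc(OC)c1C(=O)O | intermediate
10 | benzyl 2-methoxy-4-(methoxymethoxy)-6-pentylbenzoate | CCCCCc1cc(OCOC)cc(OC)c1C(=O)OCc1ccccc1 | intermediate
11 | benzyl 4-hydroxy-2-methoxy-6-pentylbenzoate | CCCCCc1cc(O)cc(OC)c1C(=O)OCc1ccccc1 | intermediate
12 | methyl 2,4-dihydroxy-6-methylbenzoate (methyl orsellinate) | Cc1cc(O)cc(O)c1C(=O)OC | starting material
13 | methyl 2-hydroxy-4-methoxy-6-methylbenzoate | Cc1cc(OC)cc(O)c1C(=O)OC | intermediate
14 | methyl 2-(benzyloxy)-4-methoxy-6-methylbenzoate | Cc1cc(OC)cc(OCc2ccccc2)c1C(=O)OC | intermediate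
15 | hexanoyl chloride | CCCCCC(Cl)=O | starting material
16 | N,O-dimethylhydroxylamine hydrochloride | CNOC.Cl | starting material
17 | N-methoxy-N-methylhexanamide | CCCCCC(=O)N(C)OC | intermediate
18 | methyl 2-(benzyloxy)-6-(lithiomethyl)-4-methoxybenzoate | [Li]Cc1cc(OC)cc(OCc2ccccc2)c1C(=O)OC | intermediate (not isolated)
19 | lithium alkoxide adduct of 18 to 17 | CCCCCC(O[Li])(Cc1cc(OC)cc(OCc2ccccc2)c1C(=O)OC)N(C)OC | intermediate (not isolated)
20 | methyl 2-(benzyloxy)-4-methoxy-6-(2-oxoheptyl)benzoate | CCCCCC(=O)Cc1cc(OC)cc(OCc2ccccc2)c1C(=O)OC | intermediate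
21 | methyl 2-(benzyloxy)-4-methoxy-6-[(2-pentyl-1,3-dioxolan-2-yl)methyl]benzoate | CCCCCC1(Cc2cc(OC)cc(OCc3ccccc3)c2C(=O)OC)OCCO1 | intermediate
22 | 2-(benzyloxy)-4-methoxy-6-[(2-pentyl-1,3-dioxolan-2-yl)methyl]benzoic acid | CCCCCC1(Cc2cc(OC)cc(OCc3ccccc3)c2C(=O)O)OCCO1 | intermediate
23 | O-acylisourea of 22 with DCC | CCCCCC1(Cc2cc(OC)cc(OCc3ccccc3)c2C(=O)OC(=NC2CCCCC2)NC2CCCCC2)OCCO1 | intermediate (not isolated)
24 | benzyl 4-({2-(benzyloxy)-4-methoxy-6-[(2-pentyl-1,3-dioxolan-2-yl)methyl]benzoyl}oxy)-2-methoxy-6-pentylbenzoate | CCCCCC1(Cc2cc(OC)cc(OCc3ccccc3)c2C(=O)Oc2cc(CCCCC)c(C(=O)OCc3ccccc3)c(OC)c2)OCCO1 | intermediate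
25 | benzyl 4-{[2-(benzyloxy)-4-methoxy-6-(2-oxoheptyl)benzoyl]oxy}-2-methoxy-6-pentylbenzoate | CCCCCC(=O)Cc1cc(OC)cc(OCc2ccccc2)c1C(=O)Oc1cc(CCCCC)c(C(=O)OCc2ccccc2)c(OC)c1 | intermediate
26 | confluentic acid | CCCCCC(=O)Cc1cc(OC)cc(O)c1C(=O)Oc1cc(CCCCC)c(C(=O)O)c(OC)c1 | target

**Totals**
Total step count: 16.
Longest linear sequence: 10 steps (steps 1–7, then 14, 15, 16). The ring-A arm is 5 steps (8, 9, 11, 12, 13) plus step 10 for the amide.

**Three steps most likely to fail, each with a fallback**

Step 11 (lateral Claisen-type acylation; risks are proton transfer to the amide and self-condensation of the toluate anion). The fallback sets out from 14 and comes back at 20. The anion 18 is generated as before and trapped with hexanal instead of 17, an aldol-type addition that is faster than acyl transfer. This gives lithium 1-[3-(benzyloxy)-5-methoxy-2-(methoxycarbonyl)phenyl]heptan-2-olate F1, which lactonises on warming to racemic 8-(benzyloxy)-6-methoxy-3-pentylisochroman-1-one F2. KOH in aqueous MeOH opens the lactone to potassium 2-(benzyloxy)-6-(2-hydroxyheptyl)-4-methoxybenzoate F3. After evaporation this is alkylated with MeI in DMF to racemic methyl 2-(benzyloxy)-6-(2-hydroxyheptyl)-4-methoxybenzoate F4. F4 is oxidised at once with Dess–Martin periodinane (NaHCO3, CH2Cl2) to 20, which also removes the racemic carbinol centre.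

Step 14 (esterification of a di-ortho-substituted acid; risks are N-acylurea formation and sluggish acyl transfer). The fallback sets out from 22 and comes back at 24. The acid is converted with cyanuric fluoride and pyridine in CH2Cl2 at −10 °C into the isolable 2-(benzyloxy)-4-methoxy-6-[(2-pentyl-1,3-dioxolan-2-yl)methyl]benzoyl fluoride F5. This small, ketal-compatible acylating agent is then heated with phenol 11, Et3N and DMAP (1 equiv) in toluene at 60 °C to give 24.

Step 15 (ketal hydrolysis; the risk is acid-promoted attack of the liberated ketone enol on the aryl ester, giving an isocoumarin and cleaving the depside). The fallback sets out from 24 and comes back at 26, bypassing 25. Hydrogenolysis first (H2, 10% Pd/C, EtOAc) gives 4-({2-hydroxy-4-methoxy-6-[(2-pentyl-1,3-dioxolan-2-yl)methyl]benzoyl}oxy)-2-methoxy-6-pentylbenzoic acid F6. The ketal is then hydrolysed last in AcOH/H2O/THF (3:1:1) at rt, so the acid step is run on the natural-product framework itself, with the ester carbonyl hydrogen-bonded to the free 2-OH.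

**Further compounds**
F1 | step 11 | lithium 1-[3-(benzyloxy)-5-methoxy-2-(methoxycarbonyl)phenyl]heptan-2-olate (racemic, not isolated) | CCCCCC(O[Li])Cc1cc(OC)cc(OCc2ccccc2)c1C(=O)OC
F2 | step 11 | 8-(benzyloxy)-6-methoxy-3-pentylisochroman-1-one (racemic) | CCCCCC1Cc2cc(OC)cc(OCc3ccccc3)c2C(=O)O1
F3 | step 11 | potassium 2-(benzyloxy)-6-(2-hydroxyheptyl)-4-methoxybenzoate (racemic) | CCCCCC(O)Cc1cc(OC)cc(OCc2ccccc2)c1C(=O)[O-].[K+]
F4 | step 11 | methyl 2-(benzyloxy)-6-(2-hydroxyheptyl)-4-methoxybenzoate (racemic) | CCCCCC(O)Cc1cc(OC)cc(OCc2ccccc2)c1C(=O)OC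
F5 | step 14 | 2-(benzyloxy)-4-methoxy-6-[(2-pentyl-1,3-dioxolan-2-yl)methyl]benzoyl fluoride | CCCCCC1(Cc2cc(OC)cc(OCc3ccccc3)c2C(F)=O)OCCO1
F6 | step 15 | 4-({2-hydroxy-4-methoxy-6-[(2-pentyl-1,3-dioxolan-2-yl)methyl]benzoyl}oxy)-2-methoxy-6-pentylbenzoic acid | CCCCCC1(Cc2cc(OC)cc(O)c2C(=O)Oc2cc(CCCCC)c(C(=O)O)c(OC)c2)OCCO1
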